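Theta ran at the temperature of the new flasks, 25 °C, so I read the pace of conversion from it, working with the share of starting material not yet turned to target.

| flask | starting material | coupling partner | protic impurity | free catalyst | temperature | remark | time |
|---|---|---|---|---|---|---|---|
| zeta | 1 M | 2 M | 0.065 M | 150 mM | 10 °C | run made earlier |  |
| theta | 1 M | 2 M | 0.44 M | 150 mM | 25 °C | run made earlier |  |
| eta | 1 M | 1.9 M | 0.20 M | 150 mM | 10 °C | run made earlier |  |
| cedar | 1.0 M | 2.00 M | 0.200 M | 50 mM | 25 °C |  | 2.0 min |
| elm | 1.0 M | 2.00 M | 0.600 M | 150 mM | 25 °C |  | 2.0 min |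
| birch | 0.50 M | 2.00 M | 0.200 M | 150 mM | 25 °C |  | 2.0 min |
| alder | 1.0 M | 2.00 M | 0.200 M | 150 mM | 25 °C |  | 2.0 min |
| maple | 1.0 M | 0.600 M | 0.200 M | 500 mM | 25 °C |  | 2.0 min |
| ash | 1.0 M | 3.00 M | 0.100 M | 150 mM | 25 °C |  | 2.0 min |

- zeta (time / min: target / %): 1.00: 15.2; 2.00: 33.2; 3.00: 43.6; 4.00: 50.6
- theta (time / s: target / %): 10.0: 4.4; 20.0: 12.3; 50.0: 26.9; 120: 35.7
- eta (time / min: target / %): 0.333: 3.2; 0.667: 7.7; 2.00: 28.9; 4.00: 45.4

(standard deviation of a reading: 1 percentage point)

- no earlier run changes the charge of free catalyst; that part of a forecast is a guess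

- ranking by amount of target, in percent of the starting material charged, from high to low, at 2.0 min (cedar / elm / birch / alder / maple / ash)
- the amount of target, in percent of the starting material charged of the flask you put first, at 2.0 min
- the amount of target, in percent of the starting material charged of the flask you put last, at 2.0 min

1. The main step first. Between 20.0 s and 50.0 s in theta, that share fell from 87.7% to 73.1%. I treated this as a pseudo-first-order fall, with a pace of 0.364 min⁻¹. Held for 2.0 min, that pace would give 51.7% target.

2. Then the fade. From 50.0 s to 120 s the pace was 0.110 min⁻¹, lower than before, and theta read 35.7%, so the fade cost 16 percentage points. The two paces sit 50.0 s apart, which gives a fade half-life, the time in which the pace halves, of 28.9 s. This is a reading, rough with a scatter of 1 point. I did not yet say what faded. After 2.0 min, 5.64% of the pace remains, so I expected these flasks to stand nearly still by then.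

3. Then the impurity. Zeta and eta, both at 10 °C, read 33.2% and 28.9% at 2.00 min. That is a drop of 4.3 points for 0.135 M more protic impurity, with slightly less coupling partner in eta as well. Applying that slope, read at the lower temperature, to theta's last reading, I reckoned alder at 43.3% and elm at 30.6%.

4. Then the rest. Ash has more coupling partner and less impurity than alder, so I put it first. Cedar has a third of the catalyst of alder, so I put it last, and that is a guess.

5. The forecast read ash > birch > alder > elm > maple > cedar, with 56% first and 17% last, holding that “the run is essentially finished by 2 min”.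

6. The flasks gave ash > birch > alder > maple > elm > cedar: ash 49.9%, cedar 16.0%, alder 40.3%, elm 29.1%.

    coupling partner + free catalyst → catalyst intermediate A (k = 0.230 M⁻¹ s⁻¹, Ea = 51.0 kJ mol⁻¹)
    catalyst intermediate A → catalyst intermediate B (k = 0.550 s⁻¹, Ea = 78.0 kJ mol⁻¹)
    starting material + catalyst intermediate B → catalyst intermediate C (k = 0.130 M⁻¹ s⁻¹, Ea = 50.0 kJ mol⁻¹)
    catalyst intermediate C → free catalyst + target (k = 38.0 s⁻¹, Ea = 55.0 kJ mol⁻¹)
    starting material + protic impurity → quenched substrate (k = 0.330 M⁻¹ s⁻¹, Ea = 37.0 kJ mol⁻¹)
    coupling partner → decomposed reagent (k = 0.0490 s⁻¹, Ea = 81.0 kJ mol⁻¹)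
    (constants at 25 °C)

7. In ash at 2.00 min, coupling partner was down to 0.0229% of its charge while free catalyst stood at 96.6%. What faded was the reagent: with the path to decomposed reagent taken away, ash reached 76.8% instead of 49.9%. With a half-life of 28.9 s, the 5.64% of pace remaining promised little from waiting, and ash at 20.0 min held 50.4%. Cedar, the second flask, stood at 16.2% at 20.0 min.

Readings and results are calculated with constants of no real substance; noise was put on by code.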